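All runs were computed on assumed constants; the scatter is artificial.

1. The ratio of two successive gains of D in the north run, 0.614, is where we begin. In that run, with [E] = 0.84 M at 82 °C, D gains 17.1% by 3.00 min, then 10 percentage points over the next equal stretch.

| flask | E | temperature | remark | time |
|---|---|---|---|---|
| west | 0.38 M | 60 °C | run made earlier |  |
| north | 0.84 M | 82 °C | run made earlier |  |
| theta | 0.56 M | 70 °C |  | 20 min |
| eta | 0.56 M |  | at 50 °C until 4.0 min, from then on at 90 °C | 20 min |
| alpha | 0.56 M | 50 °C |  | 20 min |
| gamma | 0.56 M | 90 °C |  | 20 min |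

- west (time / min: D / %): 2.00: 1.4; 3.00: 3.1; 6.00: 4.2; 10.0: 7.9; 15.0: 11.6; 25.0: 16.3
- north (time / min: D / %): 0.667: 5.8; 1.00: 7.9; 2.00: 11.9; 3.00: 17.1; 6.00: 27.6; 8.00: 31.4

(readings scatter by 1 percentage point)

* the flask with the highest amount of D, in percent of the E charged ("all alike" if they lie within 1.5 percentage points) (theta / eta / alpha / gamma / all alike)
* final D, as a percentage of the E charged, in theta
* final D, as a percentage of the E charged, in eta
* final D, as a percentage of the E charged, in alpha
* final D, as a percentage of the E charged, in gamma

2. Follow one molecule of E. It may reach D, or it may leave towards Z and L. If each equal stretch keeps the same ratio of gains, the gains add up to 44.3%. We call this the north plateau, the level that net D in the north run heads for if the ratio holds, with whatever D loses already inside the gains; the usual term is apparent yield, and it is not the chance that a molecule of E reaches D. The same ratio gives a climb time of 6.15 min. Both are readings and carry the scatter of 1 point.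

3. Now turn the question round: what must be true for gamma to hold more D than eta? We count eta's hot minutes, 16.0 min, because even the west run, at 60 °C, gains 3.1% by 3.00 min, less than north's 17.1% by 3.00 min. On north's curve, taken over although gamma runs hotter than north, gamma's extra 4.0 min of heat buys 1.6 points of further net climb, which is 3.55% of the north plateau. So gamma leads if net D is still climbing that late, and eta leads if net D has turned down by then. The step D -> G is among those thought possible, so we lean to eta, at 41.0% on the same curve, an estimate of net D.

4. The forecast names eta: theta 30%, eta 39%, alpha 6.5%, gamma 38%. Of eta it says “slightly favoured if D drains”. Our eta figure stands above its figure.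

5. The flasks give eta as the richest in D: theta 26.9%, eta 40.5%, alpha 5.95%, gamma 36.3%.

    E ⇌ Z (K = 0.550, k = 0.0120 s⁻¹, Ea = 98.0 kJ mol⁻¹, ΔH = −20.0 kJ mol⁻¹)
    Z ⇌ L (K = 23.0, k = 0.00310 s⁻¹, Ea = 107 kJ mol⁻¹, ΔH = −33.0 kJ mol⁻¹)
    D → G (k = 7.00 × 10⁻⁴ s⁻¹, Ea = 99.0 kJ mol⁻¹)
    E → D (k = 0.00310 s⁻¹, Ea = 97.0 kJ mol⁻¹)
    (constants at 90 °C)

In gamma, D stands at 44.1% after 10.0 min and 36.3% after 20.0 min, while G rises from 13.7% to 31.0%. Against the north plateau, gamma ends 8 points short and eta 3.8 points short. A repeat of alpha at 75 °C holds 35.1% of D after 20.0 min, which is 0.792 of the north plateau, with 23.7% of E still there.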